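Per mole of J lost, I counted the moles of Q, and I read the new flask by that count.

all flasks: J 1.5 M

| run | X | remark | time |
|---|---|---|---|
| grey | 0.68 M | run made earlier |  |
| teal | 2.7 M | run made earlier |  |
| flask | 1.35 M |  | 12 h |

| run | time / h | Q / % | J / % |
|---|---|---|---|
| grey | 3.00 | 13.2 | 54.8 |
| grey | 6.00 | 13.1 | 55.6 |
| grey | 10.0 | 13.4 | 54.5 |
| grey | 12.0 | 12.6 | 54.6 |
| teal | 1.50 | 28.3 | 0.2 |
| teal | 4.00 | 28.2 | 0 |
| teal | 8.00 | 28.7 | 0.1 |
| teal | 12.0 | 28.3 | 0.2 |

(standard deviation of a reading: 0.5 percentage points)

- which holds at 12 h: what has brought the reaction to rest, or that it has not come to rest (X has run out first / all of J has reacted / it is still moving / forward and back rates have come level)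
- the Q standing at 12 h, as a percentage of the J charged

- the analysis behind the earlier runs scatters by 0.5 percentage points, standard deviation
- steps that have been proposed: J + X -> Q; J + X -> D
- the reaction counts as stopped when no species that holds the J changes by six tenths of a point or more over the second half of the time

Grey lost 0.681 M of J against 0.68 M of X charged, so J and X went one to one and X was the limiting reagent there. Teal's mean Q over the J gone at its end gave 0.284. This Q share, moles of Q per mole of J lost, is a selectivity. Grey's means gave 0.290 at a quarter of teal's X.

In the flask, cX stood below cJ, so I set Q's level at the share times cX over cJ, 25.6%.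

For the curve I read a summed second-order constant from teal's first J reading: 0.0501 M⁻¹ min⁻¹. That reading lies within the scatter of zero, so I took this as a rough, probably low estimate and not as a bound. On that figure, I reckoned Q to start rising at 1.73 M h⁻¹. I put the knee where cX fell to the J excess, 0.150 M, which I reckoned at 1.30 h with Q at 22.7%. Beyond it, I reckoned X to decay towards pseudo-first-order, with a half-life nearing 1.54 h. At 6.00 h, this estimate left cX at 0.642% of the J charged, close to the stop margin, but I committed to X running out.

The forecast said X has run out first and 25.6%, holding of the share: “It is essentially independent of X”. It put the change after 6.00 h at under about 0.5 points, where my estimate gave the figure above.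

The flask gave X has run out first and 26.0%.

    J + X → Q (k = 0.0260 M⁻¹ min⁻¹)
    J + X → D (k = 0.0640 M⁻¹ min⁻¹)

Its Q stood 0.40 percentage points above my level, and at 6.00 h its X was at 0.0780% of its charge. The neighbour with 0.81 M of X took the same reckoning: the share times 0.540 gave 15.4%. That neighbour stood at 12.0 h with Q 15.6%, D 38.4%, X at 0% of its charge, and J at 46.0%.

The runs come from a simulation with constants of no real substance; noise was put on by code.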